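**Retrosynthetic overview**
1. Rings are lettered A–F from the 2,4,6-trihydroxyphenoxy end (A–O–B–O–C–O–D–O–E–O–F). All hydroxyls are carried as methyl ethers and freed last by global BBr3 demethylation.
2. Rings A, B and D each come from 4-fluoro-3,5-dimethoxybenzaldehyde: SNAr by a phenol, then Baeyer–Villiger/Dakin (CHO → OH), which returns a phenol for the next cycle.
3. The pentaoxygenated rings E and C are built de novo on a squarate. The key C–C bond (ring C4–C5) is made by adding the acyl-anion equivalent 1-methoxyvinyllithium to a carbonyl of an aryl methyl squarate; O-methylation and thermal 4π-opening/6π-closure then form C1–C6 and give a phenol ortho to the aryloxy group.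
4. Both aryl methyl squarates are made from one isolated batch of 3-chloro-4-methoxycyclobut-3-ene-1,2-dione (squaric dichloride + MeOH).
5. Ring order: F (bought) → E (built) → D (attached) → C (built) → B (attached) → A (attached) → deprotection.

Assumption: the target has no stereocentre (it is achiral), so there is no enantiomer to select; 2 and 10 are taken as catalogue chemicals.

Shorthand in the steps: "E–F phenol", "D–E–F aldehyde" and so on mean the permethylated oligomer of the named rings, with the OH or CHO on the first-named ring. Full names are in the compound list. 1-Methoxyvinyllithium is a reagent made fresh in a second flask from methyl vinyl ether and t-BuLi each time it is needed.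

**Step 1**
Reactants: 2 squaric acid dichloride (3,4-dichlorocyclobut-3-ene-1,2-dione)
Product: 3 3-chloro-4-methoxycyclobut-3-ene-1,2-dione
Conditions: MeOH (1.0 equiv), CH2Cl2, −40 → 0 °C, N2 purge; evaporate, Kugelrohr distil; one batch, kept under Ar at −20 °C
Reagents that add atoms: methanol, CO
Why: Vinylogous acyl substitution (addition–elimination) on the vinylogous acid chloride, in which the first methoxy group is a strong vinylogous donor that deactivates the remaining C–Cl, so one equivalent of methanol stops at the ester chloride; no stereocentre is formed.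

**Step 2**
Reactants: 1 3,4,5-trimethoxyphenol; 3 3-chloro-4-methoxycyclobut-3-ene-1,2-dione
Product: 4 3-methoxy-4-(3,4,5-trimethoxyphenoxy)cyclobut-3-ene-1,2-dione
Conditions: i-Pr2NEt (1.1 equiv), CH2Cl2, −40 °C → rt
Reagents that add atoms: none
Why: Vinylogous acyl substitution (addition–elimination): the phenol esterifies the remaining vinylogous acid chloride of 3 under amine base, and the methoxy group, a poorer leaving group than chloride, stays in place.

**Step 3**
Reactants: 4 3-methoxy-4-(3,4,5-trimethoxyphenoxy)cyclobut-3-ene-1,2-dione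
Product: 9 3,4,5-trimethoxy-2-(3,4,5-trimethoxyphenoxy)phenol (E–F phenol), via lithium alkoxide adduct 5 (not isolated), via cyclobutenone methyl ether 6 (not isolated), via dienylketene 7 (not isolated), via cyclohexadienone 8 (not isolated)
Conditions: CH2=C(OMe)Li (1.1 equiv; from methyl vinyl ether, t-BuLi, THF, −78 → 0 °C), THF, −78 °C; MeOTf, −78 → 0 °C; then PhMe, 110 °C (crude 6 carried on unpurified)
Reagents that add atoms: methyl vinyl ether, COC=C; methyl triflate, COS(=O)(=O)C(F)(F)F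
Why: Proposed new method: the α-lithiated enol ether (an acyl-anion equivalent) should add 1,2 to the carbonyl of 4 that is conjugated only to the weaker aryloxy donor and flanked by the OMe-bearing carbon (the other C=O is a deactivated vinylogous methyl ester), joining two natively electrophilic carbons as ring C4–C5; MeOTf caps the tertiary alkoxide, and on heating the 4-OMe rotates outward in the conrotatory 4π opening, so the methoxyvinyl group sits cis to the ketene and 6π-electrocyclisation plus tautomerisation gives the phenol with the aryloxy group ortho to the new OH; the closest known reaction type is the Moore ring expansion of 4-alkenyl-4-alkoxycyclobutenones from dialkyl squarates and alkenyllithiums, here extended to a mixed aryl methyl squarate, and the racemic stereocentre of 6 is erased on ring opening.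

**Step 4**
Reactants: 9 E–F phenol; 10 4-fluoro-3,5-dimethoxybenzaldehyde
Product: 11 3,5-dimethoxy-4-[3,4,5-trimethoxy-2-(3,4,5-trimethoxyphenoxy)phenoxy]benzaldehyde (D–E–F aldehyde)
Conditions: Cs2CO3, DMSO, 110 °C
Reagents that add atoms: none
Why: SNAr (addition–elimination): the caesium phenoxide attacks the C–F carbon activated by the para-formyl group, and the flanking methoxy groups, twisted out of conjugation, do not cancel that activation.

**Step 5**
Reactants: 11 D–E–F aldehyde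
Product: 13 3,5-dimethoxy-4-[3,4,5-trimethoxy-2-(3,4,5-trimethoxyphenoxy)phenoxy]phenol (D–E–F phenol), via aryl formate 12 (not isolated)
Conditions: mCPBA, CH2Cl2, 0 °C → rt; then K2CO3 (cat.), MeOH, rt
Reagents that add atoms: mCPBA, OOC(=O)c1cccc(Cl)c1
Why: Baeyer–Villiger (Dakin-type) oxidation: the electron-rich aryl group migrates in the Criegee intermediate to give the aryl formate, which mild methanolysis cleaves to the phenol, as is standard for polyalkoxybenzaldehydes.

**Step 6**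
Reactants: 13 D–E–F phenol; 3 3-chloro-4-methoxycyclobut-3-ene-1,2-dione
Product: 14 D–E–F aryl methyl squarate
Conditions: 3 (1.2 equiv), i-Pr2NEt (1.3 equiv), CH2Cl2, −40 °C → rt
Reagents that add atoms: none
Why: Same vinylogous acyl substitution as step 2, with the precious phenol reacting only at the single C–Cl of the preformed chloro methoxy squarate.

**Step 7**
Reactants: 14 D–E–F aryl methyl squarate
Product: 19 C–D–E–F phenol, via lithium alkoxide adduct 15 (not isolated), via cyclobutenone methyl ether 16 (not isolated), via dienylketene 17 (not isolated), via cyclohexadienone 18 (not isolated)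
Conditions: CH2=C(OMe)Li (1.1 equiv; from methyl vinyl ether, t-BuLi, THF, −78 → 0 °C), THF, −78 °C; MeOTf, −78 → 0 °C; then PhMe, 110 °C (crude 16 carried on unpurified)
Reagents that add atoms: methyl vinyl ether, COC=C; methyl triflate, COS(=O)(=O)C(F)(F)F
Why: Proposed new method: as in step 3, the acyl-anion equivalent should add to the more electrophilic carbonyl (the one next to the OMe-bearing carbon and conjugated to the aryloxy group), and O-methylation followed by the torquoselective 4π-opening/6π-closure then builds ring C with the D-ring aryloxy group ortho to the new phenol; the closest known reaction type is the Moore squarate ring expansion, and the racemic centre of 16 is lost on ring opening.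

**Step 8**
Reactants: 19 C–D–E–F phenol; 10 4-fluoro-3,5-dimethoxybenzaldehyde
Product: 20 B–C–D–E–F aldehyde
Conditions: Cs2CO3, DMSO, 110 °C
Reagents that add atoms: none
Why: SNAr as in step 4: the only free phenol displaces the para-formyl-activated fluoride.

**Step 9**
Reactants: 20 B–C–D–E–F aldehyde
Product: 22 B–C–D–E–F phenol, via aryl formate 21 (not isolated)
Conditions: mCPBA, CH2Cl2, 0 °C → rt; then K2CO3 (cat.), MeOH, rt
Reagents that add atoms: mCPBA, OOC(=O)c1cccc(Cl)c1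
Why: Baeyer–Villiger (Dakin-type) oxidation with aryl migration, then formate methanolysis, as in step 5.

**Step 10**
Reactants: 22 B–C–D–E–F phenol; 10 4-fluoro-3,5-dimethoxybenzaldehyde
Product: 23 A–B–C–D–E–F aldehyde
Conditions: Cs2CO3, DMSO, 110 °C
Reagents that add atoms: none
Why: SNAr as in step 4; here the phenoxide is unhindered (flanked by two H), so this is the easiest of the three etherifications.

**Step 11**
Reactants: 23 A–B–C–D–E–F aldehyde
Product: 25 A–B–C–D–E–F phenol (pentadeca-O-methyl ether of the target), via aryl formate 24 (not isolated)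
Conditions: mCPBA, CH2Cl2, 0 °C → rt; then K2CO3 (cat.), MeOH, rt
Reagents that add atoms: mCPBA, OOC(=O)c1cccc(Cl)c1
Why: Baeyer–Villiger (Dakin-type) oxidation and formate methanolysis turn the formyl group into the para-hydroxyl of ring A.

**Step 12**
Reactants: 25 A–B–C–D–E–F phenol
Product: 26 CNP0114537.0 (target)
Conditions: BBr3 (ca. 30 equiv), CH2Cl2, −78 °C → rt; then H2O, under Ar; Sephadex LH-20
Reagents that add atoms: none
Why: Lewis-acid ether cleavage (BBr3 demethylation): boron coordinates each methoxy oxygen and bromide attacks the methyl carbon by SN2, while the diaryl ether bonds have no sp3 carbon and survive; hydrolysis frees all sixteen phenols.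

**Compound list**
1 | 3,4,5-trimethoxyphenol | COc1cc(O)cc(OC)c1OC | starting material
2 | squaric acid dichloride (3,4-dichlorocyclobut-3-ene-1,2-dione) | O=C1C(Cl)=C(Cl)C1=O | starting material
3 | 3-chloro-4-methoxycyclobut-3-ene-1,2-dione | COC1=C(Cl)C(=O)C1=O | intermediate
4 | 3-methoxy-4-(3,4,5-trimethoxyphenoxy)cyclobut-3-ene-1,2-dione | COC1=C(Oc2cc(OC)c(OC)c(OC)c2)C(=O)C1=O | intermediate
5 | lithium 2-methoxy-1-(1-methoxyethenyl)-4-oxo-3-(3,4,5-trimethoxyphenoxy)cyclobut-2-en-1-olate (racemic) | [Li]OC1(C(=C)OC)C(OC)=C(Oc2cc(OC)c(OC)c(OC)c2)C1=O | intermediate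
6 | 3,4-dimethoxy-4-(1-methoxyethenyl)-2-(3,4,5-trimethoxyphenoxy)cyclobut-2-en-1-one (racemic) | COC(=C)C1(OC)C(OC)=C(Oc2cc(OC)c(OC)c(OC)c2)C1=O | intermediate
7 | (3Z)-3,4,5-trimethoxy-2-(3,4,5-trimethoxyphenoxy)hexa-1,3,5-trien-1-one | O=C=C(Oc1cc(OC)c(OC)c(OC)c1)/C(OC)=C(OC)\C(OC)=C | intermediate
8 | 3,4,5-trimethoxy-2-(3,4,5-trimethoxyphenoxy)cyclohexa-2,4-dien-1-one | O=C1CC(OC)=C(OC)C(OC)=C1Oc1cc(OC)c(OC)c(OC)c1 | intermediate
9 | 3,4,5-trimethoxy-2-(3,4,5-trimethoxyphenoxy)phenol (E–F phenol) | COc1cc(O)c(Oc2cc(OC)c(OC)c(OC)c2)c(OC)c1OC | intermediate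
10 | 4-fluoro-3,5-dimethoxybenzaldehyde | COc1cc(C=O)cc(OC)c1F | starting material
11 | 3,5-dimethoxy-4-[3,4,5-trimethoxy-2-(3,4,5-trimethoxyphenoxy)phenoxy]benzaldehyde (D–E–F aldehyde) | O=Cc1cc(OC)c(Oc2cc(OC)c(OC)c(OC)c2Oc2cc(OC)c(OC)c(OC)c2)c(OC)c1 | intermediate
12 | 3,5-dimethoxy-4-[3,4,5-trimethoxy-2-(3,4,5-trimethoxyphenoxy)phenoxy]phenyl formate | O=COc1cc(OC)c(Oc2cc(OC)c(OC)c(OC)c2Oc2cc(OC)c(OC)c(OC)c2)c(OC)c1 | intermediate
13 | 3,5-dimethoxy-4-[3,4,5-trimethoxy-2-(3,4,5-trimethoxyphenoxy)phenoxy]phenol (D–E–F phenol) | Oc1cc(OC)c(Oc2cc(OC)c(OC)c(OC)c2Oc2cc(OC)c(OC)c(OC)c2)c(OC)c1 | intermediate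
14 | 3-methoxy-4-{3,5-dimethoxy-4-[3,4,5-trimethoxy-2-(3,4,5-trimethoxyphenoxy)phenoxy]phenoxy}cyclobut-3-ene-1,2-dione (D–E–F aryl methyl squarate) | COC1=C(Oc2cc(OC)c(Oc3cc(OC)c(OC)c(OC)c3Oc3cc(OC)c(OC)c(OC)c3)c(OC)c2)C(=O)C1=O | intermediate
15 | lithium 2-methoxy-1-(1-methoxyethenyl)-4-oxo-3-{3,5-dimethoxy-4-[3,4,5-trimethoxy-2-(3,4,5-trimethoxyphenoxy)phenoxy]phenoxy}cyclobut-2-en-1-olate (racemic) | [Li]OC1(C(=C)OC)C(OC)=C(Oc2cc(OC)c(Oc3cc(OC)c(OC)c(OC)c3Oc3cc(OC)c(OC)c(OC)c3)c(OC)c2)C1=O | intermediate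
16 | 3,4-dimethoxy-4-(1-methoxyethenyl)-2-{3,5-dimethoxy-4-[3,4,5-trimethoxy-2-(3,4,5-trimethoxyphenoxy)phenoxy]phenoxy}cyclobut-2-en-1-one (racemic) | COC(=C)C1(OC)C(OC)=C(Oc2cc(OC)c(Oc3cc(OC)c(OC)c(OC)c3Oc3cc(OC)c(OC)c(OC)c3)c(OC)c2)C1=O | intermediate
17 | (3Z)-3,4,5-trimethoxy-2-{3,5-dimethoxy-4-[3,4,5-trimethoxy-2-(3,4,5-trimethoxyphenoxy)phenoxy]phenoxy}hexa-1,3,5-trien-1-one | O=C=C(Oc1cc(OC)c(Oc2cc(OC)c(OC)c(OC)c2Oc2cc(OC)c(OC)c(OC)c2)c(OC)c1)/C(OC)=C(OC)\C(OC)=C | intermediate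
18 | 3,4,5-trimethoxy-2-{3,5-dimethoxy-4-[3,4,5-trimethoxy-2-(3,4,5-trimethoxyphenoxy)phenoxy]phenoxy}cyclohexa-2,4-dien-1-one | O=C1CC(OC)=C(OC)C(OC)=C1Oc1cc(OC)c(Oc2cc(OC)c(OC)c(OC)c2Oc2cc(OC)c(OC)c(OC)c2)c(OC)c1 | intermediate
19 | 2-{3,5-dimethoxy-4-[3,4,5-trimethoxy-2-(3,4,5-trimethoxyphenoxy)phenoxy]phenoxy}-3,4,5-trimethoxyphenol (C–D–E–F phenol) | COc1cc(O)c(Oc2cc(OC)c(Oc3cc(OC)c(OC)c(OC)c3Oc3cc(OC)c(OC)c(OC)c3)c(OC)c2)c(OC)c1OC | intermediate
20 | 4-(2-{3,5-dimethoxy-4-[3,4,5-trimethoxy-2-(3,4,5-trimethoxyphenoxy)phenoxy]phenoxy}-3,4,5-trimethoxyphenoxy)-3,5-dimethoxybenzaldehyde (B–C–D–E–F aldehyde) | O=Cc1cc(OC)c(Oc2cc(OC)c(OC)c(OC)c2Oc2cc(OC)c(Oc3cc(OC)c(OC)c(OC)c3Oc3cc(OC)c(OC)c(OC)c3)c(OC)c2)c(OC)c1 | intermediate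
21 | 4-(2-{3,5-dimethoxy-4-[3,4,5-trimethoxy-2-(3,4,5-trimethoxyphenoxy)phenoxy]phenoxy}-3,4,5-trimethoxyphenoxy)-3,5-dimethoxyphenyl formate | O=COc1cc(OC)c(Oc2cc(OC)c(OC)c(OC)c2Oc2cc(OC)c(Oc3cc(OC)c(OC)c(OC)c3Oc3cc(OC)c(OC)c(OC)c3)c(OC)c2)c(OC)c1 | intermediate
22 | 4-(2-{3,5-dimethoxy-4-[3,4,5-trimethoxy-2-(3,4,5-trimethoxyphenoxy)phenoxy]phenoxy}-3,4,5-trimethoxyphenoxy)-3,5-dimethoxyphenol (B–C–D–E–F phenol) | Oc1cc(OC)c(Oc2cc(OC)c(OC)c(OC)c2Oc2cc(OC)c(Oc3cc(OC)c(OC)c(OC)c3Oc3cc(OC)c(OC)c(OC)c3)c(OC)c2)c(OC)c1 | intermediate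
23 | 4-[4-(2-{3,5-dimethoxy-4-[3,4,5-trimethoxy-2-(3,4,5-trimethoxyphenoxy)phenoxy]phenoxy}-3,4,5-trimethoxyphenoxy)-3,5-dimethoxyphenoxy]-3,5-dimethoxybenzaldehyde (A–B–C–D–E–F aldehyde) | O=Cc1cc(OC)c(Oc2cc(OC)c(Oc3cc(OC)c(OC)c(OC)c3Oc3cc(OC)c(Oc4cc(OC)c(OC)c(OC)c4Oc4cc(OC)c(OC)c(OC)c4)c(OC)c3)c(OC)c2)c(OC)c1 | intermediate
24 | 4-[4-(2-{3,5-dimethoxy-4-[3,4,5-trimethoxy-2-(3,4,5-trimethoxyphenoxy)phenoxy]phenoxy}-3,4,5-trimethoxyphenoxy)-3,5-dimethoxyphenoxy]-3,5-dimethoxyphenyl formate | O=COc1cc(OC)c(Oc2cc(OC)c(Oc3cc(OC)c(OC)c(OC)c3Oc3cc(OC)c(Oc4cc(OC)c(OC)c(OC)c4Oc4cc(OC)c(OC)c(OC)c4)c(OC)c3)c(OC)c2)c(OC)c1 | intermediate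
25 | 4-[4-(2-{3,5-dimethoxy-4-[3,4,5-trimethoxy-2-(3,4,5-trimethoxyphenoxy)phenoxy]phenoxy}-3,4,5-trimethoxyphenoxy)-3,5-dimethoxyphenoxy]-3,5-dimethoxyphenol (A–B–C–D–E–F phenol) | Oc1cc(OC)c(Oc2cc(OC)c(Oc3cc(OC)c(OC)c(OC)c3Oc3cc(OC)c(Oc4cc(OC)c(OC)c(OC)c4Oc4cc(OC)c(OC)c(OC)c4)c(OC)c3)c(OC)c2)c(OC)c1 | intermediate
26 | CNP0114537.0: 2-[3,5-dihydroxy-4-(3,4,5-trihydroxy-2-{3,5-dihydroxy-4-[3,4,5-trihydroxy-2-(3,4,5-trihydroxyphenoxy)phenoxy]phenoxy}phenoxy)phenoxy]benzene-1,3,5-triol (achiral) | Oc1cc(O)c(Oc2cc(O)c(Oc3cc(O)c(O)c(O)c3Oc3cc(O)c(Oc4cc(O)c(O)c(O)c4Oc4cc(O)c(O)c(O)c4)c(O)c3)c(O)c2)c(O)c1 | target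

**Step count and risks**
Total steps: 12. Longest linear sequence: 12 steps, from 2 (2 → 3 → 4 → 9 → 11 → 13 → 14 → 19 → 20 → 22 → 23 → 25 → 26).

Most likely to fail:

1. Step 7 (the same concern applies to step 3). The regioselectivity of the organolithium addition to a mixed aryl methyl squarate is unproven, and attack at the aryloxy-bearing carbon or at the wrong carbonyl would give isomers or destroy the advanced phenol. The fallback sets out from 13 and comes back at 19, bypassing 14–18. A Cu-catalysed Ullmann coupling (CuI, picolinic acid, K3PO4, DMSO, 90 °C) of 13 with commercial 2-bromo-3,4,5-trimethoxybenzaldehyde gives 2-{3,5-dimethoxy-4-[3,4,5-trimethoxy-2-(3,4,5-trimethoxyphenoxy)phenoxy]phenoxy}-3,4,5-trimethoxybenzaldehyde F1. mCPBA oxidises it to the corresponding aryl formate F2, and K2CO3/MeOH releases 19.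

2. Step 8 (the same concern applies to steps 4 and 10). The fluoride is flanked by two methoxy groups and the phenoxide carries an ortho aryloxy group, so the uncatalysed SNAr may be too slow for the aldehyde to survive. The fallback sets out from 19 and comes back at 20. The ether is made instead by Cu-catalysed Ullmann coupling (CuI, picolinic acid, K3PO4, DMSO, 90 °C) with commercial 4-bromo-3,5-dimethoxybenzaldehyde, which gives 20 directly, so no new compound arises (F0).

3. Step 12. Fifteen demethylations on one molecule may stop short, and the free hexadecaphenol oxidises in air and is hard to purify. The fallback sets out from 25 and comes back at 26. The crude BBr3 product is not purified but peracetylated (Ac2O, pyridine, DMAP) to the hexadecaacetate of the target F3, which is stable and can be separated on silica from partly methylated material. Acid-catalysed methanolysis (HCl in degassed MeOH, 40 °C, Ar) then frees 26.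

**Further compounds**
F1 | step 7 | 2-{3,5-dimethoxy-4-[3,4,5-trimethoxy-2-(3,4,5-trimethoxyphenoxy)phenoxy]phenoxy}-3,4,5-trimethoxybenzaldehyde | O=Cc1cc(OC)c(OC)c(OC)c1Oc1cc(OC)c(Oc2cc(OC)c(OC)c(OC)c2Oc2cc(OC)c(OC)c(OC)c2)c(OC)c1
F2 | step 7 | 2-{3,5-dimethoxy-4-[3,4,5-trimethoxy-2-(3,4,5-trimethoxyphenoxy)phenoxy]phenoxy}-3,4,5-trimethoxyphenyl formate | O=COc1cc(OC)c(OC)c(OC)c1Oc1cc(OC)c(Oc2cc(OC)c(OC)c(OC)c2Oc2cc(OC)c(OC)c(OC)c2)c(OC)c1
F0 | step 8 | none | none
F3 | step 12 | hexadecaacetate of the target (every OH of 26 as OAc) | CC(=O)Oc1cc(OC(C)=O)c(Oc2cc(OC(C)=O)c(Oc3cc(OC(C)=O)c(OC(C)=O)c(OC(C)=O)c3Oc3cc(OC(C)=O)c(Oc4cc(OC(C)=O)c(OC(C)=O)c(OC(C)=O)c4Oc4cc(OC(C)=O)c(OC(C)=O)c(OC(C)=O)c4)c(OC(C)=O)c3)c(OC(C)=O)c2)c(OC(C)=O)c1
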